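**Retrosynthetic overview**

- Feature: number the oxane O1, C2 (4‑hydroxyphenyl), C3 (cinnamyl), C4, C5 (aryl carbinol), C6. The units ArCH(O1)–C3–CH2(styryl) and ArCH(OH)–C5–C6H2 are the same anti‑aldol triad, exchanged by a twofold axis through C4, so the target is a desymmetrised C2‑symmetric 2,4‑bis(aryl‑hydroxymethyl)pentane‑1,5‑diol.
- The three aryl silyl ethers come off last. Before that, O1–C6 is cut (Williamson closure of the benzylic oxygen at C2 onto the primary carbon); this oxane is the only ring and is formed in the penultimate step.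
- The CH2–CH= bond of the cinnamyl arm is cut next: Negishi coupling of a primary alkyl iodide with an (E)‑β‑bromostyrene made from p‑coumaric acid.
- The two homotopic CH2O arms go back to two imides. C2–C3 and C5–C(carbinol) are then cut together: a two‑directional magnesium‑catalysed anti‑aldol of the glutaryl bis‑imide with two molecules of a 4‑silyloxybenzaldehyde.

Key step: step 3

Remark: the phenols are carried as triisopropylsilyl ethers and the aliphatic oxygens as triethylsilyl ethers, so that buffered HF can free the aliphatic oxygens while the aryl ethers stay. The sense of induction assumed for the magnesium aldol is that of the chelated Z‑enolate reacting on the face away from the benzyl group.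

**Route**

Step 1
Reactants: 1 glutaryl chloride; 2 (R)-4-benzyl-1,3-oxazolidin-2-one
Product: 3 1,5-bis[(R)-4-benzyl-2-oxo-1,3-oxazolidin-3-yl]pentane-1,5-dione
Conditions: 2 (2.1 equiv), n-BuLi (2.05 equiv), THF, −78 °C; then 1 (1.0 equiv), −78 → 0 °C
Reagents that add atoms: none
Why: N‑acylation of the lithiated oxazolidinone by the diacid chloride is a standard imide formation and touches no stereocentre.

Step 2
Reactants: 4 4-hydroxybenzaldehyde
Product: 5 4-(triisopropylsilyloxy)benzaldehyde
Conditions: i-Pr3SiCl (1.1 equiv), imidazole (2 equiv), DMF, rt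
Reagents that add atoms: chlorotriisopropylsilane, CC(C)[Si](Cl)(C(C)C)C(C)C
Why: imidazole‑promoted O‑silylation of a phenol gives an aryl silyl ether that tolerates amine base, hydride and alkoxide and is later removed by fluoride.

Step 3
Reactants: 3 glutaryl bis‑imide; 5 4-(triisopropylsilyloxy)benzaldehyde (2.6 equiv)
Product: 6 (2S,4S)-1,5-bis[(R)-4-benzyl-2-oxo-1,3-oxazolidin-3-yl]-2,4-bis{(R)-[4-(triisopropylsilyloxy)phenyl](trimethylsilyloxy)methyl}pentane-1,5-dione
Conditions: MgCl2 (0.4 equiv), Et3N (5 equiv), Me3SiCl (4 equiv), EtOAc, 23 °C, 24–48 h; filtration through Et3N‑deactivated silica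
Reagents that add atoms: chlorotrimethylsilane, C[Si](C)(C)Cl
Why: Each acyloxazolidinone is bound by MgCl2 as a chelate and deprotonated by Et3N to the chelated Z‑magnesium enolate, which adds to the non‑enolisable aldehyde 5; Me3SiCl then silylates the magnesium aldolate, releasing the metal for turnover and making the addition irreversible. The closest known reaction is the magnesium halide‑catalysed direct anti‑aldol of N‑acyloxazolidinones with aromatic aldehydes, applied here to both ends of one glutaryl chain. No ring is closed: the two new C–C bonds are those that become C2–C3 and C5–C(carbinol) of the target. At each end the aldehyde meets the enolate face turned away from the benzyl group of the metal‑chelated (R)‑auxiliary, which fixes the alpha carbon as S, and the boat‑like arrangement of the chelated enolate places aryl and chain anti, which fixes the carbinol carbon as R. The step needs the same anti, auxiliary‑controlled outcome twice; the three‑carbon spacer keeps the two imides from interacting, so the C2‑symmetric adduct should dominate, any wrong‑sense event ends as a diastereomer that is removed after the next step, and the double reaction raises the enantiomeric purity of the major isomer. Excess Me3SiCl is used so that silylation outruns the one side reaction peculiar to this substrate, transfer of the far acyl group to the aldolate oxygen with closure of a six‑membered lactone.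

Step 4
Reactants: 6 bis(trimethylsilyl) ether of the bis‑aldol adduct
Product: 8 (2S,4S)-1,5-bis[(R)-4-benzyl-2-oxo-1,3-oxazolidin-3-yl]-2,4-bis{(R)-(triethylsilyloxy)[4-(triisopropylsilyloxy)phenyl]methyl}pentane-1,5-dione, via free bis-aldol diol 7 (not isolated)
Conditions: 1 M aq. HCl/THF (1:5), 0 °C, 15 min; NaHCO3 quench, extraction; then Et3SiOTf (3 equiv), 2,6‑lutidine (5 equiv), CH2Cl2, −78 → 0 °C
Reagents that add atoms: triethylsilyl trifluoromethanesulfonate, CC[Si](CC)(CC)OS(=O)(=O)C(F)(F)F
Why: dilute acid hydrolyses only the labile Me3Si ethers and the freed benzylic alcohols are recapped at once by silyl triflate silylation, because in 7 each hydroxyl sits delta to the far imide carbonyl and would lactonise on storage; no stereocentre is touched and minor diastereomers are separated here.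

Step 5
Reactants: 8 bis(triethylsilyl) ether bis‑imide
Product: 9 (2R,4R)-2,4-bis{(R)-(triethylsilyloxy)[4-(triisopropylsilyloxy)phenyl]methyl}pentane-1,5-diol
Conditions: LiBH4 (5 equiv), MeOH (5 equiv), Et2O, 0 °C → rt; aq. NH4Cl
Reagents that add atoms: none
Why: reductive cleavage of N‑acyloxazolidinones by LiBH4/MeOH attacks the exocyclic carbonyl, gives the primary alcohols without epimerisation of the adjacent centres and releases the auxiliary for recovery (the descriptor change S to R is only a priority change).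

Step 6
Reactants: 9 C2‑symmetric diol
Product: 10 (2R,4R)-5-(triethylsilyloxy)-2,4-bis{(R)-(triethylsilyloxy)[4-(triisopropylsilyloxy)phenyl]methyl}pentan-1-ol
Conditions: Et3SiCl (1.0 equiv), imidazole (1.5 equiv), CH2Cl2, −40 → 0 °C; unreacted 9 recycled
Reagents that add atoms: chlorotriethylsilane, CC[Si](Cl)(CC)CC
Why: statistical mono‑silylation of a diol whose two CH2OH groups are homotopic through the C2 axis, so only one mono‑ether can form; the silylated arm becomes C6 and the free arm the cinnamyl arm.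

Step 7
Reactants: 10 mono‑alcohol
Product: 11 (2S,4R)-1-iodo-5-(triethylsilyloxy)-2,4-bis{(R)-(triethylsilyloxy)[4-(triisopropylsilyloxy)phenyl]methyl}pentane
Conditions: PPh3 (1.5 equiv), I2 (1.5 equiv), imidazole (3 equiv), CH2Cl2, 0 °C → rt
Reagents that add atoms: iodine, II
Why: Appel‑type iodination of a primary alcohol through its alkoxyphosphonium salt under imidazole buffering, which leaves the silyl ethers and the adjacent stereocentre intact.

Step 8
Reactants: 12 p‑coumaric acid
Product: 14 (E)-3-[4-(triisopropylsilyloxy)phenyl]prop-2-enoic acid, via silyl ester 13 (not isolated)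
Conditions: i-Pr3SiCl (2.3 equiv), imidazole (5 equiv), DMF, rt; then AcOH/THF/H2O (3:1:1), rt
Reagents that add atoms: chlorotriisopropylsilane, CC(C)[Si](Cl)(C(C)C)C(C)C
Why: exhaustive silylation followed by selective hydrolysis of the far more labile silyl ester gives the phenol‑protected acid, which keeps N‑bromosuccinimide off the ring in the next step.

Step 9
Reactants: 14 silyl‑protected coumaric acid
Product: 15 (E)-1-(2-bromoethenyl)-4-(triisopropylsilyloxy)benzene
Conditions: N‑bromosuccinimide (1.1 equiv), LiOAc (0.2 equiv), MeCN/H2O (19:1), rt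
Reagents that add atoms: N‑bromosuccinimide, O=C1CCC(=O)N1Br
Why: catalytic Hunsdiecker‑type bromodecarboxylation; the electron‑rich cinnamate is brominated at the alpha carbon and loses CO2 from the benzylic cation to give the E alkenyl bromide.

Step 10
Reactants: 11 primary iodide; 15 (E)‑alkenyl bromide (1.3 equiv)
Product: 17 (1E,4S,6R)-7-(triethylsilyloxy)-4,6-bis{(R)-(triethylsilyloxy)[4-(triisopropylsilyloxy)phenyl]methyl}-1-[4-(triisopropylsilyloxy)phenyl]hept-1-ene, via alkylzinc iodide 16 (not isolated)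
Conditions: Zn dust (4 equiv, activated with BrCH2CH2Br and Me3SiCl), DMF, rt; then 15, Pd(OAc)2 (5 mol%), SPhos (10 mol%), THF/DMF, rt → 40 °C
Reagents that add atoms: zinc, [Zn] (held by intermediate 16 only)
Why: Negishi coupling, in which zinc inserts into the primary C–I bond and 16 transmetalates to the alkenylpalladium bromide formed from 15 and zerovalent palladium; the bulky biaryl phosphine favours reductive elimination over β‑hydride elimination, the alkene geometry is retained and the silylated CH2O arm cannot quench the organozinc.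

Step 11
Reactants: 17 coupled tris(triethylsilyl) ether
Product: 18 (2R,4S,6E)-2,4-bis{(R)-hydroxy[4-(triisopropylsilyloxy)phenyl]methyl}-7-[4-(triisopropylsilyloxy)phenyl]hept-6-en-1-ol
Conditions: HF·pyridine, pyridine, THF, 0 °C → rt
Reagents that add atoms: none
Why: selective desilylation with buffered acidic fluoride, which cleaves alkyl triethylsilyl ethers far faster than aryl triisopropylsilyl ethers, so the three aliphatic hydroxyls are freed while the phenols stay masked and no phenoxide can compete in the ring closure.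

Step 12
Reactants: 18 triol
Product: 20 (2R,3S,5R)-5-{(R)-hydroxy[4-(triisopropylsilyloxy)phenyl]methyl}-2-[4-(triisopropylsilyloxy)phenyl]-3-{(E)-3-[4-(triisopropylsilyloxy)phenyl]prop-2-enyl}oxane, via primary tosylate 19 (not isolated)
Conditions: NaH (3.5 equiv), THF, 0 °C; then 1-(p-toluenesulfonyl)imidazole (1.05 equiv), 0 °C → rt
Reagents that add atoms: 1-(p-toluenesulfonyl)imidazole, Cc1ccc(cc1)S(=O)(=O)n1ccnc1 (its sulfonyl group is held by intermediate 19 only)
Why: one‑pot Williamson etherification, in which the primary alkoxide is sulfonylated first and the alkoxide on the benzylic carbon next to the cinnamyl‑bearing carbon displaces the tosylate by 6‑exo‑tet closure, whereas the other benzylic alkoxide could only close an oxetane; substitution occurs at the CH2, so all four stereocentres are retained.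

Step 13
Reactants: 20 tris(triisopropylsilyl) oxane
Product: 21 (2R,3S,5R)-5-[(R)-hydroxy(4-hydroxyphenyl)methyl]-2-(4-hydroxyphenyl)-3-[(E)-3-(4-hydroxyphenyl)prop-2-enyl]oxane (target)
Conditions: Bu4NF (4 equiv), AcOH (4 equiv), THF, 0 °C → rt; aq. NH4Cl
Reagents that add atoms: none
Why: fluoride desilylation of the three aryl silyl ethers under acetic acid buffering, which avoids both the strong base and the strong acid that could ionise the p‑hydroxybenzylic C–O bonds.

**Compound list**

1 | glutaryl chloride | O=C(Cl)CCCC(=O)Cl | starting material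
2 | (R)-4-benzyl-1,3-oxazolidin-2-one | O=C1N[C@H](Cc2ccccc2)CO1 | starting material
3 | 1,5-bis[(R)-4-benzyl-2-oxo-1,3-oxazolidin-3-yl]pentane-1,5-dione | O=C(CCCC(=O)N1[C@H](Cc2ccccc2)COC1=O)N1[C@H](Cc2ccccc2)COC1=O | intermediate
4 | 4-hydroxybenzaldehyde | O=Cc1ccc(O)cc1 | starting material
5 | 4-(triisopropylsilyloxy)benzaldehyde | O=Cc1ccc(O[Si](C(C)C)(C(C)C)C(C)C)cc1 | intermediate
6 | bis(trimethylsilyl) ether of the C2‑symmetric bis‑anti‑aldol adduct (2S,4S; carbinols R) | O=C(N1[C@H](Cc2ccccc2)COC1=O)[C@H]([C@@H](O[Si](C)(C)C)c1ccc(O[Si](C(C)C)(C(C)C)C(C)C)cc1)C[C@@H]([C@@H](O[Si](C)(C)C)c1ccc(O[Si](C(C)C)(C(C)C)C(C)C)cc1)C(=O)N1[C@H](Cc2ccccc2)COC1=O | intermediate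
7 | free bis‑anti‑aldol diol (2S,4S; carbinols R) | O=C(N1[C@H](Cc2ccccc2)COC1=O)[C@H]([C@@H](O)c1ccc(O[Si](C(C)C)(C(C)C)C(C)C)cc1)C[C@@H]([C@@H](O)c1ccc(O[Si](C(C)C)(C(C)C)C(C)C)cc1)C(=O)N1[C@H](Cc2ccccc2)COC1=O | intermediate
8 | bis(triethylsilyl) ether of the bis‑aldol adduct | O=C(N1[C@H](Cc2ccccc2)COC1=O)[C@H]([C@@H](O[Si](CC)(CC)CC)c1ccc(O[Si](C(C)C)(C(C)C)C(C)C)cc1)C[C@@H]([C@@H](O[Si](CC)(CC)CC)c1ccc(O[Si](C(C)C)(C(C)C)C(C)C)cc1)C(=O)N1[C@H](Cc2ccccc2)COC1=O | intermediate
9 | (2R,4R)-2,4-bis{(R)-(triethylsilyloxy)[4-(triisopropylsilyloxy)phenyl]methyl}pentane-1,5-diol | OC[C@H]([C@@H](O[Si](CC)(CC)CC)c1ccc(O[Si](C(C)C)(C(C)C)C(C)C)cc1)C[C@@H]([C@@H](O[Si](CC)(CC)CC)c1ccc(O[Si](C(C)C)(C(C)C)C(C)C)cc1)CO | intermediate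
10 | mono(triethylsilyl) ether of diol 9 | OC[C@H]([C@@H](O[Si](CC)(CC)CC)c1ccc(O[Si](C(C)C)(C(C)C)C(C)C)cc1)C[C@@H]([C@@H](O[Si](CC)(CC)CC)c1ccc(O[Si](C(C)C)(C(C)C)C(C)C)cc1)CO[Si](CC)(CC)CC | intermediate
11 | primary iodide (2S,4R) | IC[C@H]([C@@H](O[Si](CC)(CC)CC)c1ccc(O[Si](C(C)C)(C(C)C)C(C)C)cc1)C[C@@H]([C@@H](O[Si](CC)(CC)CC)c1ccc(O[Si](C(C)C)(C(C)C)C(C)C)cc1)CO[Si](CC)(CC)CC | intermediate
12 | p‑coumaric acid | O=C(O)/C=C/c1ccc(O)cc1 | starting material
13 | triisopropylsilyl (E)-3-[4-(triisopropylsilyloxy)phenyl]prop-2-enoate | CC(C)[Si](OC(=O)/C=C/c1ccc(O[Si](C(C)C)(C(C)C)C(C)C)cc1)(C(C)C)C(C)C | intermediate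
14 | (E)-3-[4-(triisopropylsilyloxy)phenyl]prop-2-enoic acid | O=C(O)/C=C/c1ccc(O[Si](C(C)C)(C(C)C)C(C)C)cc1 | intermediate
15 | (E)-1-(2-bromoethenyl)-4-(triisopropylsilyloxy)benzene | Br/C=C/c1ccc(O[Si](C(C)C)(C(C)C)C(C)C)cc1 | intermediate
16 | alkylzinc iodide from 11 | I[Zn]C[C@H]([C@@H](O[Si](CC)(CC)CC)c1ccc(O[Si](C(C)C)(C(C)C)C(C)C)cc1)C[C@@H]([C@@H](O[Si](CC)(CC)CC)c1ccc(O[Si](C(C)C)(C(C)C)C(C)C)cc1)CO[Si](CC)(CC)CC | intermediate
17 | coupled (1E,4S,6R)-heptene, tris(triethylsilyl) ether | CC(C)[Si](Oc1ccc(/C=C/C[C@H]([C@@H](O[Si](CC)(CC)CC)c2ccc(O[Si](C(C)C)(C(C)C)C(C)C)cc2)C[C@@H]([C@@H](O[Si](CC)(CC)CC)c2ccc(O[Si](C(C)C)(C(C)C)C(C)C)cc2)CO[Si](CC)(CC)CC)cc1)(C(C)C)C(C)C | intermediate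
18 | (2R,4S,6E)-triol, phenols still silylated | CC(C)[Si](Oc1ccc(/C=C/C[C@H]([C@@H](O)c2ccc(O[Si](C(C)C)(C(C)C)C(C)C)cc2)C[C@@H]([C@@H](O)c2ccc(O[Si](C(C)C)(C(C)C)C(C)C)cc2)CO)cc1)(C(C)C)C(C)C | intermediate
19 | primary p‑toluenesulfonate of 18 | CC(C)[Si](Oc1ccc(/C=C/C[C@H]([C@@H](O)c2ccc(O[Si](C(C)C)(C(C)C)C(C)C)cc2)C[C@@H]([C@@H](O)c2ccc(O[Si](C(C)C)(C(C)C)C(C)C)cc2)COS(=O)(=O)c2ccc(C)cc2)cc1)(C(C)C)C(C)C | intermediate
20 | (2R,3S,5R)-oxane, tris(triisopropylsilyl) ether, carbinol R | CC(C)[Si](Oc1ccc(/C=C/C[C@H]2C[C@@H]([C@@H](O)c3ccc(O[Si](C(C)C)(C(C)C)C(C)C)cc3)CO[C@H]2c2ccc(O[Si](C(C)C)(C(C)C)C(C)C)cc2)cc1)(C(C)C)C(C)C | intermediate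
21 | CNP0182155.1 | Oc1ccc(/C=C/C[C@H]2C[C@@H]([C@@H](O)c3ccc(O)cc3)CO[C@H]2c2ccc(O)cc2)cc1 | target

**Step count**

Total steps: 13. Longest linear sequence: 10 (steps 1, 3, 4, 5, 6, 7, 10, 11, 12, 13); steps 2 and 8–9 are side branches.

**Steps most likely to fail**

Step 3. The second enolisation and addition may lag behind the first. The magnesium aldolate may acylate onto the far imide before it is silylated. Reversible addition of the electron‑rich aldehyde may erode the anti selectivity. Fallback from 3, returning at 7: both imides are enolised stoichiometrically with Bu2BOTf and i‑Pr2NEt in CH2Cl2 at 0 °C to the bis(dibutylboron) Z‑enolate F1. F1 is added at −78 °C to aldehyde 5 precomplexed with Et2AlCl. This open‑transition‑state anti‑aldol uses the same chelated enolate face, is irreversible at low temperature and leaves no free magnesium alkoxide. Buffered aqueous methanolic work‑up gives 7, which is silylated directly to 8 as in the second half of step 4.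

Step 10. Zinc insertion at the β‑branched primary iodide may be slow, the organozinc may be protonated, and β‑hydride elimination at palladium may give isomerised or reduced material. Fallback from 15 and 11, returning at 17, with the polarity of the coupling reversed. Bromide 15 is dehydrobrominated with LDA (2.2 equiv, THF, −78 → 0 °C, then NH4Cl) to 1-ethynyl-4-(triisopropylsilyloxy)benzene F2. Hydrozirconation with Cp2Zr(H)Cl in THF gives the (E)‑alkenylzirconocene chloride F3. F3 is coupled with iodide 11 as the electrophile (Pd(acac)2, LiBr, THF/NMP, 55 °C) to give 17 without any metalation at the hindered sp3 carbon.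

Step 12. Sulfonylation may lose site selectivity, with a benzylic alkoxide reacting and then ionising or eliminating, and closure may be slow because the C2 aryl group must sit axial. Fallback from 17, returning at 20, with the sites separated by protecting groups instead of by rate. The primary triethylsilyl ether of 17 alone is cleaved with buffered HF·pyridine in THF at −20 °C to the primary alcohol F4. MsCl and Et3N in CH2Cl2 at 0 °C give the mesylate F5. HF·pyridine at rt then removes the two benzylic triethylsilyl groups to give the diol mesylate F6. KOtBu in THF at 0 °C closes F6 to 20.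

**Further compounds**

F1 | step 3 | bis(dibutylboron) Z,Z‑enolate of 3 | CCCCB(CCCC)O/C(N1[C@H](Cc2ccccc2)COC1=O)=C\C/C=C(\OB(CCCC)CCCC)N1[C@H](Cc2ccccc2)COC1=O
F2 | step 10 | 1-ethynyl-4-(triisopropylsilyloxy)benzene | C#Cc1ccc(O[Si](C(C)C)(C(C)C)C(C)C)cc1
F3 | step 10 | (E)-2-[4-(triisopropylsilyloxy)phenyl]ethenylzirconocene chloride | Cl[Zr](/C=C/c1ccc(O[Si](C(C)C)(C(C)C)C(C)C)cc1)(C1C=CC=C1)C1C=CC=C1
F4 | step 12 | primary alcohol with both benzylic triethylsilyl ethers kept | CC(C)[Si](Oc1ccc(/C=C/C[C@H]([C@@H](O[Si](CC)(CC)CC)c2ccc(O[Si](C(C)C)(C(C)C)C(C)C)cc2)C[C@@H]([C@@H](O[Si](CC)(CC)CC)c2ccc(O[Si](C(C)C)(C(C)C)C(C)C)cc2)CO)cc1)(C(C)C)C(C)C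
F5 | step 12 | primary methanesulfonate of F4 | CC(C)[Si](Oc1ccc(/C=C/C[C@H]([C@@H](O[Si](CC)(CC)CC)c2ccc(O[Si](C(C)C)(C(C)C)C(C)C)cc2)C[C@@H]([C@@H](O[Si](CC)(CC)CC)c2ccc(O[Si](C(C)C)(C(C)C)C(C)C)cc2)COS(C)(=O)=O)cc1)(C(C)C)C(C)C
F6 | step 12 | diol methanesulfonate | CC(C)[Si](Oc1ccc(/C=C/C[C@H]([C@@H](O)c2ccc(O[Si](C(C)C)(C(C)C)C(C)C)cc2)C[C@@H]([C@@H](O)c2ccc(O[Si](C(C)C)(C(C)C)C(C)C)cc2)COS(C)(=O)=O)cc1)(C(C)C)C(C)C
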